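**Plan**
1. Numbering: decalin carbons C1–C10 and benzylic C11 as in avarane terpenoids; ring A = cyclohexene, ring B = C5–C6–C7–C8–C9–C10; α = face of H-10 and 5-Me, β = face of 8-Me and 9-Me.
2. Retrosynthetic cuts, in order: oxazole C2 (orthoacetate) and aryl C–N; C11–aryl (aryllithium + aldehyde); C4–CH3 (enol triflate); C8–C9 of ring B; C9=C11 (metathesis); C5–CH3 and C10–C9 (conjugate addition/methylation); C5–C6 (Birch alkylation).
3. Enabling feature: C9 is quaternary, carries the one-carbon branch C11 and adjoins methine C8, so C11 can be read as a former ring atom between C9 and C8; a 9,11-epoxide in the seven-membered ring C5–C6–C7–C8–C11–C9–C10 contracts to ring B and extrudes C11 as CHO.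
4. Forward order: chain C6–C7–C8–C11 is attached to a cyclohexenone (ring A), the seven-membered ring is closed by metathesis, epoxidised and contracted to ring B, then the arene is added and the benzoxazole closed last.
5. Stereochemistry: C8 from an oxazolidinone-controlled conjugate addition; C10 from a ligand-controlled copper conjugate addition; C5 by enolate methylation trans to the C10 substituent; C9 by α-face epoxidation followed by a stereospecific 1,2-shift (inversion at C9, retention at C8).

Key step: step 10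

Remark: 4-methoxybenzene-1,3-diol is taken as commercially available.

Step 1
Reactants: 1 4-benzyloxazolidin-2-one (enantiomer chosen for the 3S configuration of 4); 2 (E)-but-2-enoyl chloride
Product: 3 4-benzyl-3-[(E)-but-2-enoyl]oxazolidin-2-one
Conditions: n-BuLi, THF, −78 °C; then 2, −78 → 0 °C
Reagents that add atoms: none
Why: N-acylation of the lithiated oxazolidinone by the acid chloride (standard auxiliary loading); no stereocentre is formed.

Step 2
Reactants: 3 4-benzyl-3-[(E)-but-2-enoyl]oxazolidin-2-one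
Product: 4 4-benzyl-3-[(3S)-3-methylpent-4-enoyl]oxazolidin-2-one
Conditions: CH2=CHMgBr, CuBr·SMe2 (20 mol %), THF, −78 → −20 °C; then H2O
Reagents that add atoms: vinylmagnesium bromide, C=C[Mg]Br
Why: Copper-catalysed conjugate addition of a Grignard reagent to the chelated syn-s-cis N-enoyl oxazolidinone; vinyl should add to the β-carbon anti to the benzyl group, the chosen auxiliary enantiomer setting C8 as S.

Step 3
Reactants: 4 4-benzyl-3-[(3S)-3-methylpent-4-enoyl]oxazolidin-2-one
Product: 5 (S)-3-methylpent-4-en-1-ol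
Conditions: LiBH4, H2O (1 equiv), Et2O, 0 °C
Reagents that add atoms: none
Why: Reductive cleavage of the imide to the primary alcohol with return of the auxiliary; C8 is not epimerisable under these conditions.

Step 4
Reactants: 5 (S)-3-methylpent-4-en-1-ol
Product: 6 (S)-5-iodo-3-methylpent-1-ene
Conditions: I2, PPh3, imidazole, CH2Cl2, 0 °C → rt
Reagents that add atoms: iodine, II
Why: Appel-type iodination of the primary alcohol (SN2 at CH2); C8 is untouched.

Step 5
Reactants: 7 2-methoxybenzoic acid; 6 (S)-5-iodo-3-methylpent-1-ene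
Product: 9 2-[(3S)-3-methylpent-4-en-1-yl]cyclohex-2-en-1-one, via diene acid 8 (not isolated)
Conditions: Li, NH3(l)/THF, −78 °C; then 6; NH4Cl; then 2 M HCl, MeOH, reflux
Reagents that add atoms: water, O
Why: Birch reduction–alkylation of 2-methoxybenzoic acid at C1, then acid hydrolysis of the enol ether, decarboxylation of the β-keto acid and conjugation, the standard entry to 2-alkylcyclohex-2-enones; no ring stereocentre remains and C8 is remote.

Step 6
Reactants: 9 2-[(3S)-3-methylpent-4-en-1-yl]cyclohex-2-en-1-one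
Product: 11 (2R,3S)-2-methyl-2-[(3S)-3-methylpent-4-en-1-yl]-3-(prop-1-en-2-yl)cyclohexan-1-one, via bromomagnesium enolate 10 (not isolated)
Conditions: CH2=C(CH3)MgBr, Cu(OTf)2 (5 mol %), C2-symmetric 4,5-diphenylimidazolinium salt as chiral carbene precursor (6 mol %, antipode chosen for 10S), Et2O, −30 °C; then MeI, HMPA, −30 °C → rt
Reagents that add atoms: isopropenylmagnesium bromide, CC(=C)[Mg]Br; iodomethane, CI
Why: Copper-catalysed asymmetric conjugate addition of a Grignard reagent to an α-substituted cyclohexenone sets C10 under ligand control (C8 is too remote to interfere), and the regiodefined enolate is methylated anti to the new isopropenyl group, so 5-Me ends trans to isopropenyl and cis to H-10.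

Step 7
Reactants: 11 (2R,3S)-2-methyl-2-[(3S)-3-methylpent-4-en-1-yl]-3-(prop-1-en-2-yl)cyclohexan-1-one
Product: 12 (4aR,7S,9aS)-4a,7,9-trimethyl-1,2,3,4a,5,6,7,9a-octahydro-4H-benzo[7]annulen-4-one
Conditions: second-generation Grubbs catalyst RuCl2(=CHPh)(PCy3)(H2IMes) (5 mol %), toluene (0.005 M), 80 °C
Reagents that add atoms: none
Why: Ring-closing metathesis of the cis-disposed isopropenyl and vinyl groups closes the trisubstituted cycloheptene (C9=C11) as a cis-fused bicycle; no stereocentre is touched.

Step 8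
Reactants: 12 (4aR,7S,9aS)-4a,7,9-trimethyl-1,2,3,4a,5,6,7,9a-octahydro-4H-benzo[7]annulen-4-one
Product: 13 (4aR,7S,9aS)-4a,7,9-trimethyl-2,4a,5,6,7,9a-hexahydro-1H-benzo[7]annulen-4-yl trifluoromethanesulfonate
Conditions: KN(SiMe3)2, THF, −78 °C; then PhNTf2, −78 → 0 °C
Reagents that add atoms: N-phenylbis(trifluoromethanesulfonimide), O=S(=O)(N(c1ccccc1)S(=O)(=O)C(F)(F)F)C(F)(F)F
Why: Only C3 is enolisable (C5 is quaternary), so enolate O-triflation gives a single enol triflate, an electron-poor placeholder for the C3=C4(CH3) olefin of ring A.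

Step 9
Reactants: 13 enol triflate
Product: 14 9α,11α-epoxide of 13 (terpenoid numbering 5R,8S,9S,10R,11R; oxirane oxygen syn to H-10 and anti to 8-Me)
Conditions: dimethyldioxirane, acetone, 0 °C
Reagents that add atoms: dimethyldioxirane, CC1(C)OO1
Why: Electrophilic epoxidation of the only electron-rich olefin (the enol triflate is deactivated); the oxidant should approach C9=C11 from the α face, anti to the allylic 8-methyl group and to the allylic C10–C1 bond of ring A, which fixes the configuration of the oxirane.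

Step 10
Reactants: 14 9α,11α-epoxide
Product: 15 (1R,2S,4aR,8aR)-1-formyl-1,2,4a-trimethyl-1,2,3,4,4a,7,8,8a-octahydronaphthalen-5-yl trifluoromethanesulfonate
Conditions: methylaluminium bis(4-bromo-2,6-di-tert-butylphenoxide), MeAl(OAr)2 (20 mol %), CH2Cl2, −78 → −20 °C
Reagents that add atoms: none
Why: Meinwald (semipinacol) rearrangement: the bulky aluminium Lewis acid binds the oxirane oxygen, the C9–O bond ionises at the tertiary carbon and the ring bond C11–C8 shifts from C11 to C9 while C11 becomes the formyl carbon. The closest known reaction type is the Lewis-acid ring contraction of 1-methylcycloalkene oxides to 1-methylcycloalkanecarbaldehydes (as in α-pinene oxide to campholenic aldehyde and 5,6-epoxy steroids to B-nor aldehydes), for which bulky aryloxyaluminium reagents favour alkyl over hydride shift. Ring B is closed not by a cyclisation but by contraction of the seven-membered ring C5–C6–C7–C8–C11–C9–C10 through the 1,2-shift that makes the C8–C9 bond. C9 is formed with inversion (C8 enters anti to the departing oxygen, so the α-epoxide gives 9-Me β and CHO α), C8 migrates with retention, and C5 and C10 are untouched. The step needs C–C over C–H migration and ionisation at C9 rather than C11: the methyl group on C9 secures the regiochemistry, the twisted cycloheptane can align the C11–C8 bond with the breaking C9–O bond and gains the relief of seven-ring strain, and the enol triflate keeps ring A inert to the Lewis acid.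

Step 11
Reactants: 15 aldehyde enol triflate
Product: 16 (1R,2S,4aR,8aR)-1,2,4a,5-tetramethyl-1,2,3,4,4a,7,8,8a-octahydronaphthalene-1-carbaldehyde
Conditions: MeZnCl, Pd(PPh3)4 (5 mol %), THF, 50 °C
Reagents that add atoms: methylzinc chloride, C[Zn]Cl
Why: Negishi cross-coupling of the enol triflate installs the C4 methyl group with the double bond fixed at C3=C4; the organozinc reagent should not add to the hindered, non-enolisable aldehyde.

Step 12
Reactants: 17 4-methoxybenzene-1,3-diol
Product: 18 1-methoxy-2,4-bis(methoxymethoxy)benzene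
Conditions: MOMCl, i-Pr2NEt, CH2Cl2, 0 °C → rt
Reagents that add atoms: chloromethyl methyl ether, COCCl
Why: O-Alkylation of both phenols; the MOM ethers protect and later act as ortho-directing groups.

Step 13
Reactants: 18 1-methoxy-2,4-bis(methoxymethoxy)benzene; 16 aldehyde
Product: 20 [3-methoxy-2,6-bis(methoxymethoxy)phenyl][(1R,2S,4aR,8aR)-1,2,4a,5-tetramethyl-1,2,3,4,4a,7,8,8a-octahydronaphthalen-1-yl]methanol (both C11 epimers), via aryllithium 19 (not isolated)
Conditions: 18, n-BuLi, TMEDA, THF, 0 °C; then 16, −78 → 0 °C; H2O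
Reagents that add atoms: none
Why: Directed ortho-lithiation between the two MOM ethers, then 1,2-addition of the aryllithium to the neopentyl aldehyde (the usual way to join drimane-type aldehydes to oxygenated arenes); the carbinol centre C11 forms as a mixture and is removed in step 14.

Step 14
Reactants: 20 benzylic alcohol
Product: 21 1-methoxy-2,4-bis(methoxymethoxy)-3-{[(1R,2S,4aR,8aS)-1,2,4a,5-tetramethyl-1,2,3,4,4a,7,8,8a-octahydronaphthalen-1-yl]methyl}benzene
Conditions: Li, NH3(l)/THF, −78 → −33 °C; then NH4Cl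
Reagents that add atoms: none
Why: Dissolving-metal hydrogenolysis of the benzylic C–O bond through the arene radical anion; MOM ethers and the trisubstituted olefin are inert and no cation is generated next to quaternary C9.

Step 15
Reactants: 21 coupled arene
Product: 23 5-methoxy-2,4-bis(methoxymethoxy)-3-{[(1R,2S,4aR,8aS)-1,2,4a,5-tetramethyl-1,2,3,4,4a,7,8,8a-octahydronaphthalen-1-yl]methyl}aniline, via aryllithium 22 (not isolated)
Conditions: n-BuLi, TMEDA, THF, 0 °C; then LiNHOMe (from MeONH2 and MeLi), −78 → −15 °C; H2O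
Reagents that add atoms: methoxyamine, CON
Why: Directed ortho-lithiation at the only ring position ortho to a MOM ether, then electrophilic amination of the aryllithium by lithium methoxyamide, which transfers NH.

Step 16
Reactants: 23 aniline
Product: 25 5-methoxy-2-methyl-7-{[(1R,2S,4aR,8aS)-1,2,4a,5-tetramethyl-1,2,3,4,4a,7,8,8a-octahydronaphthalen-1-yl]methyl}-1,3-benzoxazol-6-ol, via aminoresorcinol 24 (not isolated)
Conditions: HCl (1.25 M in MeOH), 25 °C, argon; concentrate; MeC(OEt)3, 70 °C; aq. NaHCO3
Reagents that add atoms: triethyl orthoacetate, CCOC(C)(OCC)OCC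
Why: Acid methanolysis of both MOM ethers, then condensation of the o-aminophenol with the orthoester (imidate formation and cyclisation with loss of ethanol) gives the 2-methylbenzoxazole; only the hydroxyl ortho to nitrogen can cyclise, and the other remains as the free 6-OH.

**Compound list**
1 | 4-benzyloxazolidin-2-one (one enantiomer; hand of the auxiliary not drawn in 1, 3 or 4) | O=C1OCC(Cc2ccccc2)N1 | starting material
2 | (E)-but-2-enoyl chloride | C/C=C/C(=O)Cl | starting material
3 | 4-benzyl-3-[(E)-but-2-enoyl]oxazolidin-2-one | O=C1OCC(Cc2ccccc2)N1C(=O)/C=C/C | intermediate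
4 | 4-benzyl-3-[(3S)-3-methylpent-4-enoyl]oxazolidin-2-one | O=C1OCC(Cc2ccccc2)N1C(=O)C[C@H](C)C=C | intermediate
5 | (S)-3-methylpent-4-en-1-ol | C=C[C@@H](C)CCO | intermediate
6 | (S)-5-iodo-3-methylpent-1-ene | C=C[C@@H](C)CCI | intermediate
7 | 2-methoxybenzoic acid | COc1ccccc1C(=O)O | starting material
8 | 2-methoxy-1-[(3S)-3-methylpent-4-en-1-yl]cyclohexa-2,5-diene-1-carboxylic acid (both C1 epimers, not isolated) | COC1=CCC=CC1(CC[C@H](C)C=C)C(=O)O | intermediate
9 | 2-[(3S)-3-methylpent-4-en-1-yl]cyclohex-2-en-1-one | O=C1CCCC=C1CC[C@H](C)C=C | intermediate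
10 | bromomagnesium enolate of (3S)-2-[(3S)-3-methylpent-4-en-1-yl]-3-(prop-1-en-2-yl)cyclohexanone (not isolated) | C=C(C)[C@@H]1CCCC(O[Mg]Br)=C1CC[C@H](C)C=C | intermediate
11 | (2R,3S)-2-methyl-2-[(3S)-3-methylpent-4-en-1-yl]-3-(prop-1-en-2-yl)cyclohexan-1-one | O=C1CCC[C@@H](C(C)=C)[C@@]1(C)CC[C@H](C)C=C | intermediate
12 | (4aR,7S,9aS)-4a,7,9-trimethyl-1,2,3,4a,5,6,7,9a-octahydro-4H-benzo[7]annulen-4-one (cis-fused; 8-Me trans to H-10) | CC1=C[C@@H](C)CC[C@@]2(C)C(=O)CCC[C@@H]12 | intermediate
13 | (4aR,7S,9aS)-4a,7,9-trimethyl-2,4a,5,6,7,9a-hexahydro-1H-benzo[7]annulen-4-yl trifluoromethanesulfonate | CC1=C[C@@H](C)CC[C@@]2(C)C(OS(=O)(=O)C(F)(F)F)=CCC[C@@H]12 | intermediate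
14 | 9α,11α-epoxide of 13 (oxirane syn to H-10, anti to 8-Me) | C[C@]12[C@H](O1)[C@@H](C)CC[C@@]3(C)C(OS(=O)(=O)C(F)(F)F)=CCC[C@@H]23 | intermediate
15 | (1R,2S,4aR,8aR)-1-formyl-1,2,4a-trimethyl-1,2,3,4,4a,7,8,8a-octahydronaphthalen-5-yl trifluoromethanesulfonate | O=C[C@]1(C)[C@@H](C)CC[C@@]2(C)C(OS(=O)(=O)C(F)(F)F)=CCC[C@@H]12 | intermediate
16 | (1R,2S,4aR,8aR)-1,2,4a,5-tetramethyl-1,2,3,4,4a,7,8,8a-octahydronaphthalene-1-carbaldehyde | O=C[C@]1(C)[C@@H](C)CC[C@@]2(C)C(C)=CCC[C@@H]12 | intermediate
17 | 4-methoxybenzene-1,3-diol | COc1ccc(O)cc1O | starting material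
18 | 1-methoxy-2,4-bis(methoxymethoxy)benzene | COCOc1ccc(OC)c(OCOC)c1 | intermediate
19 | [3-methoxy-2,6-bis(methoxymethoxy)phenyl]lithium (not isolated) | COCOc1ccc(OC)c(OCOC)c1[Li] | intermediate
20 | [3-methoxy-2,6-bis(methoxymethoxy)phenyl][(1R,2S,4aR,8aR)-1,2,4a,5-tetramethyl-1,2,3,4,4a,7,8,8a-octahydronaphthalen-1-yl]methanol (both C11 epimers) | COCOc1ccc(OC)c(OCOC)c1C(O)[C@]1(C)[C@@H](C)CC[C@@]2(C)C(C)=CCC[C@@H]12 | intermediate
21 | 1-methoxy-2,4-bis(methoxymethoxy)-3-{[(1R,2S,4aR,8aS)-1,2,4a,5-tetramethyl-1,2,3,4,4a,7,8,8a-octahydronaphthalen-1-yl]methyl}benzene | COCOc1ccc(OC)c(OCOC)c1C[C@]1(C)[C@@H](C)CC[C@@]2(C)C(C)=CCC[C@@H]12 | intermediate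
22 | 6-lithio derivative of 21, lithium ortho to the MOM ether remote from OMe (not isolated) | COCOc1c([Li])cc(OC)c(OCOC)c1C[C@]1(C)[C@@H](C)CC[C@@]2(C)C(C)=CCC[C@@H]12 | intermediate
23 | 5-methoxy-2,4-bis(methoxymethoxy)-3-{[(1R,2S,4aR,8aS)-1,2,4a,5-tetramethyl-1,2,3,4,4a,7,8,8a-octahydronaphthalen-1-yl]methyl}aniline | COCOc1c(N)cc(OC)c(OCOC)c1C[C@]1(C)[C@@H](C)CC[C@@]2(C)C(C)=CCC[C@@H]12 | intermediate
24 | 4-amino-6-methoxy-2-{[(1R,2S,4aR,8aS)-1,2,4a,5-tetramethyl-1,2,3,4,4a,7,8,8a-octahydronaphthalen-1-yl]methyl}benzene-1,3-diol (present as its hydrochloride, not isolated) | COc1cc(N)c(O)c(C[C@]2(C)[C@@H](C)CC[C@@]3(C)C(C)=CCC[C@@H]23)c1O | intermediate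
25 | 5-methoxy-2-methyl-7-{[(1R,2S,4aR,8aS)-1,2,4a,5-tetramethyl-1,2,3,4,4a,7,8,8a-octahydronaphthalen-1-yl]methyl}-1,3-benzoxazol-6-ol (CNP0149771.1) | COc1cc2nc(C)oc2c(C[C@]2(C)[C@@H](C)CC[C@@]3(C)C(C)=CCC[C@@H]23)c1O | target

**Totals**
Total step count: 16. Longest linear sequence: 15 steps (steps 1–11 and 13–16, from 1 and 2 to 25).

**Steps most likely to fail**

Step 10. A 1,2-hydride shift from C11 (or proton loss from the C9 cation) may compete with the C8 shift, so that the ring is not contracted. The fallback runs the contraction through a halohydrin salt, in which the migrating bond must stand anti to a C9–Br bond, and it sets out from 13. NBS in wet THF at 0 °C should add from the α face and give, after opening by water at C9, bromohydrin F1 (9β-OH, 11α-Br). K2CO3 in MeOH closes it to the β-epoxide F2. MgBr2·OEt2 in Et2O opens F2 at tertiary C9 with inversion to the bromomagnesium alkoxide of bromohydrin F3 (9α-Br, 11β-O). On warming, C8 displaces bromide from the β face (semipinacol ring contraction of a trans-2-halocycloalkanol salt). This double inversion gives the same aldehyde, and the route is rejoined at 15.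

Step 6. Ligand control over the face of C10 may be insufficient for an alkenyl Grignard reagent on the α-alkyl enone, and the magnesium enolate may methylate sluggishly. The fallback gives up catalyst control and uses the enantiopure C8 centre as an internal resolving element; it sets out from 9. Isopropenylmagnesium bromide with CuBr·SMe2 (cat.) in THF at −78 °C, then MeI/HMPA, without chiral ligand, gives via enolate 10 and its C10 epimer, enolate F4, ketone 11 together with its ring diastereomer, ketone F5. Metathesis as in step 7 converts the mixture into 12 and the diastereomeric bicyclic ketone F6. These rigid ketones should be separable by chromatography, and the route is rejoined at 12.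

Step 9. Facial selectivity may be poor or reversed if the homoallylic 5-methyl group shields the α face. The fallback inverts the facial outcome through a halohydrin and sets out from 13. NBS in wet THF would then also attack from the β face, and water opens the bromonium ion at C9 from the α face to give bromohydrin F7 (9α-OH, 11β-Br). K2CO3 in MeOH closes it with inversion at C11 to the α-epoxide, and the route is rejoined at 14.

**Further compounds**
F1 | step 10 | bromohydrin of 13 with 9β-OH and 11α-Br | C[C@]1(O)[C@H](Br)[C@@H](C)CC[C@@]2(C)C(OS(=O)(=O)C(F)(F)F)=CCC[C@@H]12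
F2 | step 10 | 9β,11β-epoxide of 13 (C9/C11 diastereomer of 14) | C[C@@]12[C@@H](O1)[C@@H](C)CC[C@@]3(C)C(OS(=O)(=O)C(F)(F)F)=CCC[C@@H]23
F3 | step 10 | bromohydrin with 9α-Br and 11β-OH (formed as its bromomagnesium alkoxide) | C[C@@]1(Br)[C@@H](O)[C@@H](C)CC[C@@]2(C)C(OS(=O)(=O)C(F)(F)F)=CCC[C@@H]12
F4 | step 6 | bromomagnesium enolate, C10 epimer of 10 | C=C(C)[C@H]1CCCC(O[Mg]Br)=C1CC[C@H](C)C=C
F5 | step 6 | (2S,3R)-2-methyl-2-[(3S)-3-methylpent-4-en-1-yl]-3-(prop-1-en-2-yl)cyclohexan-1-one | O=C1CCC[C@H](C(C)=C)[C@]1(C)CC[C@H](C)C=C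
F6 | step 6 | (4aS,7S,9aR)-4a,7,9-trimethyl-1,2,3,4a,5,6,7,9a-octahydro-4H-benzo[7]annulen-4-one | CC1=C[C@@H](C)CC[C@]2(C)C(=O)CCC[C@H]12
F7 | step 9 | bromohydrin of 13 with 9α-OH and 11β-Br | C[C@@]1(O)[C@@H](Br)[C@@H](C)CC[C@@]2(C)C(OS(=O)(=O)C(F)(F)F)=CCC[C@@H]12
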